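Everything rests on cutting ring B between C1, the gem-dimethyl carbon, and C6, the side-chain carbinol whose ring neighbours are C1 and the methyl carbinol C5. C5 with its methyl, C4, C3 and C6 then correspond to C2 with its methyl, C3, C4 and C1 of (R)-citramalic acid. The key step delivers a hydrogen atom to an isopropenyl group and lets the tertiary C1 radical add to an ynone carbonyl, so that the C1–C6 bond, ring B and the C6 stereocentre arise in one operation from an acyclic bis(silyloxy) ynone. The ethynyl triol is then turned into an (E)-vinylstannane and joined last to a bromobutenolide bearing the ring A polyenyne.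

Key step: step 8

Remark: ring B is numbered C1 (CMe2), C2, C3 (CHOH), C4, C5 (C(Me)OH), C6 (carbinol bearing the chain); the configurations of 13 and 14 were checked atom by atom against the target (C3 S, C5 R, C6 hydroxyl trans to the C5 oxygen and cis to the C3 oxygen).
Remark: in precursor 13 both oxygens carry triethylsilyl groups (stable in warm ethanol, installed together, no hydrogen bond from the C5 oxygen to the ketone) and the alkyne carries triisopropylsilyl (no solvolysis of the silyl ynone, distal alkyne carbon shielded); C3 is set by reagent-controlled allylation of an aldehyde, independent of any directing effect of the tertiary C5 hydroxyl.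
Assumption: (R)-citramalic acid, (4R,6R)-actinol, (E)-3-methylpent-2-en-4-yn-1-ol and the other starting materials are purchasable; all polyenes (step 16 onward) are handled under argon in the dark.

**Ring B (steps 1–10)**

Step 1
Reactants: 1 (R)-citramalic acid
Product: 2 2-[(4R)-2,2,4-trimethyl-5-oxo-1,3-dioxolan-4-yl]acetic acid
Conditions: Me2C(OMe)2, TsOH·H2O (cat.), rt
Reagents that add atoms: 2,2-dimethoxypropane COC(C)(C)OC
Why: Acid-catalysed acetal exchange closes the five-membered dioxolanone on the α-hydroxy acid unit only (acetonide formation), so the two carboxyl groups are told apart while the quaternary stereocentre is left untouched.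

Step 2
Reactants: 2 2-[(4R)-2,2,4-trimethyl-5-oxo-1,3-dioxolan-4-yl]acetic acid
Product: 3 (5R)-5-(2-hydroxyethyl)-2,2,5-trimethyl-1,3-dioxolan-4-one
Conditions: BH3·SMe2, THF, 0 °C → rt; MeOH quench
Reagents that add atoms: none
Why: Borane reduces the free carboxylic acid much faster than the lactone-like dioxolanone carbonyl (chemoselective borane reduction), and a neutral methanol quench avoids acid-promoted lactonisation of the new alcohol.

Step 3
Reactants: 3 (5R)-5-(2-hydroxyethyl)-2,2,5-trimethyl-1,3-dioxolan-4-one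
Product: 4 2-[(4R)-2,2,4-trimethyl-5-oxo-1,3-dioxolan-4-yl]acetaldehyde
Conditions: Dess–Martin periodinane, pyridine, CH2Cl2, 0 °C → rt
Reagents that add atoms: none
Why: Dess–Martin oxidation under pyridine buffering stops cleanly at the aldehyde and keeps the medium free of acid that could open the dioxolanone.

Step 4
Reactants: 4 2-[(4R)-2,2,4-trimethyl-5-oxo-1,3-dioxolan-4-yl]acetaldehyde; 5 2-methylallylmagnesium chloride
Product: 8 (5R)-5-[(2S)-2-hydroxy-4-methylpent-4-en-1-yl]-2,2,5-trimethyl-1,3-dioxolan-4-one, via B-(2-methylallyl)diisopinocampheylborane 6 (not isolated), via diisopinocampheylborinate of the adduct 7 (not isolated)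
Conditions: (−)-Ipc2BOMe [from (+)-α-pinene], 5, Et2O, −78 °C → rt; then 4, −78 °C; then 30% H2O2, pH 7 phosphate buffer, MeOH, 0 °C
Reagents that add atoms: none
Why: Brown asymmetric allylboration with the methallylborane from (+)-α-pinene-derived (−)-Ipc2BOMe is reagent-controlled through a closed chair transition state and should deliver the methallyl group to the Si face of the aldehyde, which sets C3 as S (anti to the C5 oxygen in the extended chain), the remote quaternary centre having little say, and the buffered peroxide work-up spares the dioxolanone.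

Step 5
Reactants: 8 (5R)-5-[(2S)-2-hydroxy-4-methylpent-4-en-1-yl]-2,2,5-trimethyl-1,3-dioxolan-4-one
Product: 9 (2R,4S)-2,4-dihydroxy-N-methoxy-N,2,6-trimethylhept-6-enamide
Conditions: MeNHOMe·HCl, i-PrMgCl, THF, −20 → 0 °C; used at once in step 6
Reagents that add atoms: N,O-dimethylhydroxylamine hydrochloride CNOC.Cl
Why: Weinreb aminolysis of the activated dioxolanone by the magnesium amide expels acetone from the hemiketal and gives the α-hydroxy Weinreb amide without touching either stereocentre, and any γ-lactone formed from 8 on handling would be opened to the same amide.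

Step 6
Reactants: 9 (2R,4S)-2,4-dihydroxy-N-methoxy-N,2,6-trimethylhept-6-enamide
Product: 10 (2R,4S)-N-methoxy-N,2,6-trimethyl-2,4-bis[(triethylsilyl)oxy]hept-6-enamide
Conditions: Et3SiOTf, 2,6-lutidine, CH2Cl2, −78 → 0 °C
Reagents that add atoms: triethylsilyl trifluoromethanesulfonate CC[Si](CC)(CC)OS(=O)(=O)C(F)(F)F
Why: Silyl triflate with 2,6-lutidine (standard silyl ether formation) is reactive enough to cap the hindered tertiary hydroxyl together with the secondary one in a single operation, which also blocks relactonisation onto the amide.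

Step 7
Reactants: 10 (2R,4S)-N-methoxy-N,2,6-trimethyl-2,4-bis[(triethylsilyl)oxy]hept-6-enamide; 11 (triisopropylsilyl)acetylene
Product: 13 (4R,6S)-4,8-dimethyl-4,6-bis[(triethylsilyl)oxy]-1-(triisopropylsilyl)non-8-en-1-yn-3-one, via lithium (triisopropylsilyl)acetylide 12 (not isolated)
Conditions: 11, n-BuLi, THF, −78 °C; then 10, −78 → 0 °C; aq NH4Cl
Reagents that add atoms: none
Why: Weinreb ketone synthesis: the lithium acetylide adds once because the N-methoxy group holds the tetrahedral intermediate as a chelate until aqueous work-up, and the α-silyloxy quaternary centre cannot epimerise.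

Step 8
Reactants: 13 (4R,6S)-4,8-dimethyl-4,6-bis[(triethylsilyl)oxy]-1-(triisopropylsilyl)non-8-en-1-yn-3-one
Product: 14 (1S,2R,4S)-2,6,6-trimethyl-2,4-bis[(triethylsilyl)oxy]-1-[(triisopropylsilyl)ethynyl]cyclohexan-1-ol
Conditions: Fe(acac)3 (1.0 equiv), PhSiH3 (3 equiv), degassed EtOH–(CH2OH)2 5:1, 0.02 M, 60 °C
Reagents that add atoms: none
Why: Proposed new method: the iron hydride formed from Fe(acac)3 and PhSiH3 transfers a hydrogen atom to the terminal CH2 of the 1,1-disubstituted alkene, the nucleophilic tertiary radical at C1 adds to the carbonyl carbon C6 of the ynone, and the alkoxy radical is reduced by divalent iron and protonated by ethanol, so that only hydrogen is added. The closest known reaction type is the iron-hydride hydrogen-atom-transfer reductive cyclisation of alkene-tethered ketones to tertiary alcohols, which has not been shown for an ynone acceptor or for an acyclic chain with fully substituted carbons on both sides of the new bond. Ring B closes 6-exo-trig onto C=O through a chair, whereas attack on either alkyne carbon would need a seven- or eight-membered ring and the distal alkyne carbon is shielded by the triisopropylsilyl group. The new stereocentre C6 is controlled by the two existing centres: in the chair with the C3 silyloxy group and the C5 methyl equatorial, the C5–O bond is axial and the carbonyl oxygen should take the opposite axial site (opposed C–O dipoles, slim alkyne equatorial), which gives the C6 hydroxyl trans to the C5 oxygen and cis to the C3 oxygen. The step needs hydrogen-atom transfer to the electron-rich alkene in preference to the ynone and capture of the alkoxy radical faster than its reopening; the silyl cap on the C5 oxygen (no hydrogen bond to the ketone), high dilution and excess silane are meant to secure this.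

Step 9
Reactants: 14 (1S,2R,4S)-2,6,6-trimethyl-2,4-bis[(triethylsilyl)oxy]-1-[(triisopropylsilyl)ethynyl]cyclohexan-1-ol
Product: 15 (1S,2R,4S)-1-ethynyl-2,6,6-trimethylcyclohexane-1,2,4-triol
Conditions: Bu4NF, THF, 0 °C → rt
Reagents that add atoms: none
Why: Fluoride-induced desilylation removes both triethylsilyl ethers and the alkynyl triisopropylsilyl group in one operation without affecting any stereocentre (a silyl shift between the C5 and C6 oxygens in step 8 would be erased here).

Step 10
Reactants: 15 (1S,2R,4S)-1-ethynyl-2,6,6-trimethylcyclohexane-1,2,4-triol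
Product: 16 (1R,2R,4S)-2,6,6-trimethyl-1-[(E)-2-(tributylstannyl)ethenyl]cyclohexane-1,2,4-triol
Conditions: Bu3SnH, PdCl2(PPh3)2 (2 mol %), THF, 0 °C
Reagents that add atoms: tributyltin hydride CCCC[SnH](CCCC)CCCC
Why: Palladium-catalysed hydrostannation adds Sn–H syn across the terminal alkyne, and the fully substituted propargylic carbon flanked by two quaternary carbons directs tin to the terminal carbon, giving the (E)-alkenylstannane.

**Chain phosphonate (steps 11–13)**

Step 11
Reactants: 17 (2E)-3-methylpent-2-en-4-yn-1-ol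
Product: 19 (2E)-3-methyl-5-(trimethylsilyl)pent-2-en-4-yn-1-ol, via O,C-bis(trimethylsilyl) enynol 18 (not isolated)
Conditions: n-BuLi (2.1 equiv), THF, −78 °C; Me3SiCl (2.2 equiv), −78 °C → rt; 1 M HCl, rt
Reagents that add atoms: chlorotrimethylsilane C[Si](C)(C)Cl
Why: Double deprotonation gives the alkoxide acetylide dianion, both sites are silylated, and mild acid hydrolyses only the labile O–Si bond (C-silylation of a terminal alkyne), leaving the E alkene untouched.

Step 12
Reactants: 19 (2E)-3-methyl-5-(trimethylsilyl)pent-2-en-4-yn-1-ol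
Product: 20 [(3E)-5-bromo-3-methylpent-3-en-1-yn-1-yl]trimethylsilane
Conditions: CBr4, PPh3, CH2Cl2, 0 °C
Reagents that add atoms: carbon tetrabromide BrC(Br)(Br)Br
Why: Appel bromination converts the primary allylic alcohol into the bromide by SN2 displacement under cold neutral conditions, without allylic transposition or loss of the E geometry.

Step 13
Reactants: 20 [(3E)-5-bromo-3-methylpent-3-en-1-yn-1-yl]trimethylsilane
Product: 21 diethyl [(2E)-3-methyl-5-(trimethylsilyl)pent-2-en-4-yn-1-yl]phosphonate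
Conditions: P(OEt)3, neat, 110 °C
Reagents that add atoms: triethyl phosphite CCOP(OCC)OCC
Why: Michaelis–Arbuzov reaction of the primary allylic bromide with triethyl phosphite gives the phosphonate with the E alkene retained.

**Ring A polyenyne and butenolide (steps 14–22)**

Step 14
Reactants: 22 (4R,6R)-4-hydroxy-2,2,6-trimethylcyclohexan-1-one (actinol)
Product: 23 (4R,6R)-4-[(tert-butyldimethylsilyl)oxy]-2,2,6-trimethylcyclohexan-1-one
Conditions: t-BuMe2SiCl, imidazole, DMF, rt
Reagents that add atoms: tert-butyldimethylsilyl chloride CC(C)(C)[Si](C)(C)Cl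
Why: Standard silyl ether formation protects the unhindered secondary hydroxyl so that only the ketone is deprotonated in the next step.

Step 15
Reactants: 23 (4R,6R)-4-[(tert-butyldimethylsilyl)oxy]-2,2,6-trimethylcyclohexan-1-one
Product: 25 (4R)-4-[(tert-butyldimethylsilyl)oxy]-2,6,6-trimethylcyclohex-1-en-1-yl trifluoromethanesulfonate, via lithium cyclohexenolate 24 (not isolated)
Conditions: LiN(i-Pr)2, THF, −78 °C; PhNTf2, −78 °C → rt
Reagents that add atoms: N-phenylbis(trifluoromethanesulfonimide) O=S(=O)(N(c1ccccc1)S(=O)(=O)C(F)(F)F)C(F)(F)F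
Why: The ketone has a single α-hydrogen, so deprotonation can give only the tetrasubstituted enolate, which N-phenyltriflimide traps on oxygen (enol triflate formation); the methyl-bearing stereocentre is erased on purpose and the silyloxy carbon is untouched.

Step 16
Reactants: 25 (4R)-4-[(tert-butyldimethylsilyl)oxy]-2,6,6-trimethylcyclohex-1-en-1-yl trifluoromethanesulfonate; 17 (2E)-3-methylpent-2-en-4-yn-1-ol
Product: 26 (2E)-5-{(4R)-4-[(tert-butyldimethylsilyl)oxy]-2,6,6-trimethylcyclohex-1-en-1-yl}-3-methylpent-2-en-4-yn-1-ol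
Conditions: Pd(PPh3)4 (5 mol %), CuI (10 mol %), i-Pr2NH, DMF, 50 °C
Reagents that add atoms: none
Why: Sonogashira coupling of the alkenyl triflate with the terminal alkyne of 17 forms the ring A–alkyne bond, the free allylic alcohol being tolerated and the E alkene of 17 not being involved.

Step 17
Reactants: 26 (2E)-5-{(4R)-4-[(tert-butyldimethylsilyl)oxy]-2,6,6-trimethylcyclohex-1-en-1-yl}-3-methylpent-2-en-4-yn-1-ol
Product: 27 (2E)-5-{(4R)-4-[(tert-butyldimethylsilyl)oxy]-2,6,6-trimethylcyclohex-1-en-1-yl}-3-methylpent-2-en-4-ynal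
Conditions: MnO2, CH2Cl2, rt
Reagents that add atoms: none
Why: MnO2 oxidises the allylic alcohol selectively to the conjugated aldehyde (allylic oxidation) without touching the silyl ether or isomerising the enyne.

Step 18
Reactants: 27 (2E)-5-{(4R)-4-[(tert-butyldimethylsilyl)oxy]-2,6,6-trimethylcyclohex-1-en-1-yl}-3-methylpent-2-en-4-ynal; 28 (triphenylphosphoranylidene)acetaldehyde
Product: 29 (2E,4E)-7-{(4R)-4-[(tert-butyldimethylsilyl)oxy]-2,6,6-trimethylcyclohex-1-en-1-yl}-5-methylhepta-2,4-dien-6-ynal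
Conditions: toluene, 80 °C
Reagents that add atoms: none
Why: Wittig reaction with the stabilised formylmethylene ylide extends the enal by two carbons with E selectivity, and since the dienal formed is less electrophilic than 27 a second homologation stays slow.

Step 19
Reactants: 29 (2E,4E)-7-{(4R)-4-[(tert-butyldimethylsilyl)oxy]-2,6,6-trimethylcyclohex-1-en-1-yl}-5-methylhepta-2,4-dien-6-ynal; 21 diethyl [(2E)-3-methyl-5-(trimethylsilyl)pent-2-en-4-yn-1-yl]phosphonate
Product: 31 tert-butyldimethyl({(1R)-3,5,5-trimethyl-4-[(3E,5E,7E,9E)-3,10-dimethyl-12-(trimethylsilyl)dodeca-3,5,7,9-tetraene-1,11-diyn-1-yl]cyclohex-3-en-1-yl}oxy)silane, via sodium phosphonate carbanion 30 (not isolated)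
Conditions: 21, NaN(SiMe3)2, THF, −78 °C; then 29, −78 → 0 °C
Reagents that add atoms: none
Why: Horner–Wadsworth–Emmons olefination: the allylic phosphonate anion reacts at its α-carbon with the dienal and the reversible addition followed by syn elimination favours the E disubstituted alkene, completing the all-E tetraene.

Step 20
Reactants: 31 tert-butyldimethyl({(1R)-3,5,5-trimethyl-4-[(3E,5E,7E,9E)-3,10-dimethyl-12-(trimethylsilyl)dodeca-3,5,7,9-tetraene-1,11-diyn-1-yl]cyclohex-3-en-1-yl}oxy)silane
Product: 32 (1R)-4-[(3E,5E,7E,9E)-3,10-dimethyldodeca-3,5,7,9-tetraene-1,11-diyn-1-yl]-3,5,5-trimethylcyclohex-3-en-1-ol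
Conditions: Bu4NF, THF, 0 °C → rt
Reagents that add atoms: none
Why: Fluoride cleaves the alkynyl C–Si bond and the silyl ether in one operation (desilylation), which frees the terminal alkyne and the ring A hydroxyl before the palladium steps.

Step 21
Reactants: 33 propiolic acid
Product: 34 (2E)-2,3-dibromoprop-2-enoic acid
Conditions: Br2, CHCl3, 0 °C → rt, dark
Reagents that add atoms: bromine BrBr
Why: Electrophilic anti addition of bromine to the alkyne gives the E dibromide, in which the β-bromine stands cis to the carboxyl group as needed for lactonisation.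

Step 22
Reactants: 32 (1R)-4-[(3E,5E,7E,9E)-3,10-dimethyldodeca-3,5,7,9-tetraene-1,11-diyn-1-yl]-3,5,5-trimethylcyclohex-3-en-1-ol; 34 (2E)-2,3-dibromoprop-2-enoic acid
Product: 36 (5Z)-3-bromo-5-{(2E,4E,6E,8E)-11-[(4R)-4-hydroxy-2,6,6-trimethylcyclohex-1-en-1-yl]-2,9-dimethylundeca-2,4,6,8-tetraen-10-yn-1-ylidene}furan-2(5H)-one, via bromo enynoic acid 35 (not isolated)
Conditions: 34 (1.5 equiv), Pd(PPh3)4 (5 mol %), CuI (10 mol %), Et3N, MeCN, rt, dark
Reagents that add atoms: none
Why: Tandem Sonogashira coupling and 5-exo-dig lactonisation: oxidative addition should occur at the more electrophilic β-C–Br bond with retention, and anti addition of the cis carboxylate across the metal-activated alkyne followed by protodemetalation gives the Z-ylidenebutenolide with the α-bromine kept.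

**Fragment union**

Step 23
Reactants: 36 (5Z)-3-bromo-5-{(2E,4E,6E,8E)-11-[(4R)-4-hydroxy-2,6,6-trimethylcyclohex-1-en-1-yl]-2,9-dimethylundeca-2,4,6,8-tetraen-10-yn-1-ylidene}furan-2(5H)-one; 16 (1R,2R,4S)-2,6,6-trimethyl-1-[(E)-2-(tributylstannyl)ethenyl]cyclohexane-1,2,4-triol
Product: 37 (5Z)-5-{(2E,4E,6E,8E)-11-[(4R)-4-hydroxy-2,6,6-trimethylcyclohex-1-en-1-yl]-2,9-dimethylundeca-2,4,6,8-tetraen-10-yn-1-ylidene}-3-{(E)-2-[(1R,2R,4S)-1,2,4-trihydroxy-2,6,6-trimethylcyclohexyl]ethenyl}furan-2(5H)-one (CNP0163979.1)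
Conditions: Pd2(dba)3 (5 mol %), AsPh3 (40 mol %), NMP, rt → 40 °C, dark
Reagents that add atoms: none
Why: Stille coupling joins the alkenylstannane and the α-bromobutenolide with retention of both alkene geometries under neutral conditions that tolerate the four free hydroxyls, the Z-ylidene lactone and the polyenyne.

**Compound list**

1 | (R)-citramalic acid | C[C@@](O)(CC(=O)O)C(=O)O | starting material
2 | 2-[(4R)-2,2,4-trimethyl-5-oxo-1,3-dioxolan-4-yl]acetic acid | C[C@]1(CC(=O)O)OC(C)(C)OC1=O | intermediate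
3 | (5R)-5-(2-hydroxyethyl)-2,2,5-trimethyl-1,3-dioxolan-4-one | C[C@]1(CCO)OC(C)(C)OC1=O | intermediate
4 | 2-[(4R)-2,2,4-trimethyl-5-oxo-1,3-dioxolan-4-yl]acetaldehyde | C[C@]1(CC=O)OC(C)(C)OC1=O | intermediate
5 | 2-methylallylmagnesium chloride | C=C(C)C[Mg]Cl | starting material
6 | B-(2-methylallyl)diisopinocampheylborane (isopinocampheyl groups from (+)-α-pinene) | C=C(C)CB([C@@H]1C[C@@H]2C[C@@H](C2(C)C)[C@H]1C)[C@@H]1C[C@@H]2C[C@@H](C2(C)C)[C@H]1C | intermediate
7 | diisopinocampheylborinate of 8 (O–B bond at the C3 oxygen) | C=C(C)C[C@H](OB([C@@H]2C[C@@H]3C[C@@H](C3(C)C)[C@H]2C)[C@@H]2C[C@@H]3C[C@@H](C3(C)C)[C@H]2C)C[C@@]1(C)OC(C)(C)OC1=O | intermediate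
8 | (5R)-5-[(2S)-2-hydroxy-4-methylpent-4-en-1-yl]-2,2,5-trimethyl-1,3-dioxolan-4-one | C=C(C)C[C@H](O)C[C@@]1(C)OC(C)(C)OC1=O | intermediate
9 | (2R,4S)-2,4-dihydroxy-N-methoxy-N,2,6-trimethylhept-6-enamide | C=C(C)C[C@H](O)C[C@@](C)(O)C(=O)N(C)OC | intermediate
10 | (2R,4S)-N-methoxy-N,2,6-trimethyl-2,4-bis[(triethylsilyl)oxy]hept-6-enamide | C=C(C)C[C@H](O[Si](CC)(CC)CC)C[C@@](C)(O[Si](CC)(CC)CC)C(=O)N(C)OC | intermediate
11 | (triisopropylsilyl)acetylene | C#C[Si](C(C)C)(C(C)C)C(C)C | starting material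
12 | lithium (triisopropylsilyl)acetylide | [Li+].[C-]#C[Si](C(C)C)(C(C)C)C(C)C | intermediate
13 | (4R,6S)-4,8-dimethyl-4,6-bis[(triethylsilyl)oxy]-1-(triisopropylsilyl)non-8-en-1-yn-3-one | C=C(C)C[C@H](O[Si](CC)(CC)CC)C[C@@](C)(O[Si](CC)(CC)CC)C(=O)C#C[Si](C(C)C)(C(C)C)C(C)C | intermediate
14 | (1S,2R,4S)-2,6,6-trimethyl-2,4-bis[(triethylsilyl)oxy]-1-[(triisopropylsilyl)ethynyl]cyclohexan-1-ol | CC(C)[Si](C(C)C)(C(C)C)C#C[C@@]1(O)C(C)(C)C[C@H](O[Si](CC)(CC)CC)C[C@@]1(C)O[Si](CC)(CC)CC | intermediate
15 | (1S,2R,4S)-1-ethynyl-2,6,6-trimethylcyclohexane-1,2,4-triol | C#C[C@@]1(O)C(C)(C)C[C@H](O)C[C@@]1(C)O | intermediate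
16 | (1R,2R,4S)-2,6,6-trimethyl-1-[(E)-2-(tributylstannyl)ethenyl]cyclohexane-1,2,4-triol | CCCC[Sn](CCCC)(CCCC)/C=C/[C@@]1(O)C(C)(C)C[C@H](O)C[C@@]1(C)O | intermediate
17 | (2E)-3-methylpent-2-en-4-yn-1-ol | C#C/C(C)=C/CO | starting material
18 | trimethyl{[(2E)-3-methyl-5-(trimethylsilyl)pent-2-en-4-yn-1-yl]oxy}silane | C[Si](C)(C)C#C/C(C)=C/CO[Si](C)(C)C | intermediate
19 | (2E)-3-methyl-5-(trimethylsilyl)pent-2-en-4-yn-1-ol | C[Si](C)(C)C#C/C(C)=C/CO | intermediate
20 | [(3E)-5-bromo-3-methylpent-3-en-1-yn-1-yl]trimethylsilane | C[Si](C)(C)C#C/C(C)=C/CBr | intermediate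
21 | diethyl [(2E)-3-methyl-5-(trimethylsilyl)pent-2-en-4-yn-1-yl]phosphonate | CCOP(=O)(OCC)C/C=C(C)/C#C[Si](C)(C)C | intermediate
22 | (4R,6R)-4-hydroxy-2,2,6-trimethylcyclohexan-1-one (actinol) | O=C1C(C)(C)C[C@H](O)C[C@H]1C | starting material
23 | (4R,6R)-4-[(tert-butyldimethylsilyl)oxy]-2,2,6-trimethylcyclohexan-1-one | O=C1C(C)(C)C[C@H](O[Si](C)(C)C(C)(C)C)C[C@H]1C | intermediate
24 | lithium (4R)-4-[(tert-butyldimethylsilyl)oxy]-2,6,6-trimethylcyclohex-1-en-1-olate | [Li+].CC1=C([O-])C(C)(C)C[C@H](O[Si](C)(C)C(C)(C)C)C1 | intermediate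
25 | (4R)-4-[(tert-butyldimethylsilyl)oxy]-2,6,6-trimethylcyclohex-1-en-1-yl trifluoromethanesulfonate | CC1=C(OS(=O)(=O)C(F)(F)F)C(C)(C)C[C@H](O[Si](C)(C)C(C)(C)C)C1 | intermediate
26 | (2E)-5-{(4R)-4-[(tert-butyldimethylsilyl)oxy]-2,6,6-trimethylcyclohex-1-en-1-yl}-3-methylpent-2-en-4-yn-1-ol | CC1=C(C#C/C(C)=C/CO)C(C)(C)C[C@H](O[Si](C)(C)C(C)(C)C)C1 | intermediate
27 | (2E)-5-{(4R)-4-[(tert-butyldimethylsilyl)oxy]-2,6,6-trimethylcyclohex-1-en-1-yl}-3-methylpent-2-en-4-ynal | CC1=C(C#C/C(C)=C/C=O)C(C)(C)C[C@H](O[Si](C)(C)C(C)(C)C)C1 | intermediate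
28 | (triphenylphosphoranylidene)acetaldehyde | O=CC=P(c1ccccc1)(c1ccccc1)c1ccccc1 | starting material
29 | (2E,4E)-7-{(4R)-4-[(tert-butyldimethylsilyl)oxy]-2,6,6-trimethylcyclohex-1-en-1-yl}-5-methylhepta-2,4-dien-6-ynal | CC1=C(C#C/C(C)=C/C=C/C=O)C(C)(C)C[C@H](O[Si](C)(C)C(C)(C)C)C1 | intermediate
30 | sodium salt of the α-carbanion of phosphonate 21 | [Na+].CCOP(=O)(OCC)[CH-]/C=C(C)/C#C[Si](C)(C)C | intermediate
31 | tert-butyldimethyl({(1R)-3,5,5-trimethyl-4-[(3E,5E,7E,9E)-3,10-dimethyl-12-(trimethylsilyl)dodeca-3,5,7,9-tetraene-1,11-diyn-1-yl]cyclohex-3-en-1-yl}oxy)silane | CC1=C(C#C/C(C)=C/C=C/C=C/C=C(C)/C#C[Si](C)(C)C)C(C)(C)C[C@H](O[Si](C)(C)C(C)(C)C)C1 | intermediate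
32 | (1R)-4-[(3E,5E,7E,9E)-3,10-dimethyldodeca-3,5,7,9-tetraene-1,11-diyn-1-yl]-3,5,5-trimethylcyclohex-3-en-1-ol | CC1=C(C#C/C(C)=C/C=C/C=C/C=C(C)/C#C)C(C)(C)C[C@H](O)C1 | intermediate
33 | propiolic acid | C#CC(=O)O | starting material
34 | (2E)-2,3-dibromoprop-2-enoic acid | OC(=O)/C(Br)=C\Br | intermediate
35 | (2E,6E,8E,10E,12E)-2-bromo-15-[(4R)-4-hydroxy-2,6,6-trimethylcyclohex-1-en-1-yl]-6,13-dimethylpentadeca-2,6,8,10,12-pentaene-4,14-diynoic acid (alkynyl cis to CO2H) | CC1=C(C#C/C(C)=C/C=C/C=C/C=C(C)/C#C/C=C(Br)\C(=O)O)C(C)(C)C[C@H](O)C1 | intermediate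
36 | (5Z)-3-bromo-5-{(2E,4E,6E,8E)-11-[(4R)-4-hydroxy-2,6,6-trimethylcyclohex-1-en-1-yl]-2,9-dimethylundeca-2,4,6,8-tetraen-10-yn-1-ylidene}furan-2(5H)-one | CC1=C(C#C/C(C)=C/C=C/C=C/C=C(C)/C=C2C=C(Br)C(=O)O/2)C(C)(C)C[C@H](O)C1 | intermediate
37 | (5Z)-5-{(2E,4E,6E,8E)-11-[(4R)-4-hydroxy-2,6,6-trimethylcyclohex-1-en-1-yl]-2,9-dimethylundeca-2,4,6,8-tetraen-10-yn-1-ylidene}-3-{(E)-2-[(1R,2R,4S)-1,2,4-trihydroxy-2,6,6-trimethylcyclohexyl]ethenyl}furan-2(5H)-one | CC1=C(C#C/C(C)=C/C=C/C=C/C=C(C)/C=C2C=C(/C=C/[C@@]3(O)C(C)(C)C[C@H](O)C[C@@]3(C)O)C(=O)O/2)C(C)(C)C[C@H](O)C1 | target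

**Totals and risks**

Total step count: 23. Longest linear sequence: 11 steps (steps 1–10, then step 23).

Steps most likely to fail:

1. Step 8 (radical ring closure). The tertiary radical may be reduced to the isopropyl group before it cyclises. The cyclised alkoxy radical may reopen toward the stabilised α-silyloxy C5 radical, which amounts to an acyl shift from C5 to C1. The carbonyl may also be attacked with the alkyne axial, giving the C6 epimer. The fallback uses known reactions only; it sets out from triflate 25 and alkyne 11 and comes back at triol 15. Sonogashira coupling of 25 with 11 (Pd(PPh3)4, CuI, i-Pr2NH, DMF) would give tert-butyldimethyl({(1R)-3,5,5-trimethyl-4-[(triisopropylsilyl)ethynyl]cyclohex-3-en-1-yl}oxy)silane F1. Bu4NF would remove both silyl groups to give (1R)-4-ethynyl-3,5,5-trimethylcyclohex-3-en-1-ol F2. Epoxidation directed by the homoallylic hydroxyl (VO(acac)2, t-BuOOH, toluene) would place the oxirane cis to that hydroxyl and give (1S,3S,6S)-6-ethynyl-1,5,5-trimethyl-7-oxabicyclo[4.1.0]heptan-3-ol F3. Dilute HClO4 in THF–water would then open the oxirane trans-diaxially at the methyl-bearing carbon, which is less hindered and not destabilised by the alkyne, with inversion there. This gives 15, and the route continues with step 10.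

2. Step 22 (coupling–lactonisation cascade on the polyenyne). A second coupling may occur at the α-bromine of the product, the ring may close 6-endo to a pyranone, or the polyene may isomerise during a slow cascade. The fallback separates bond formation from ring closure; it sets out from 34 and 32 and comes back at 36. Acid 34 would be esterified (EtOH, H2SO4) to ethyl (2E)-2,3-dibromoprop-2-enoate F4. Sonogashira coupling of 32 with F4 (PdCl2(PPh3)2, CuI, Et3N, THF, rt) at the β-bromine would give ethyl (2E,6E,8E,10E,12E)-2-bromo-15-[(4R)-4-hydroxy-2,6,6-trimethylcyclohex-1-en-1-yl]-6,13-dimethylpentadeca-2,6,8,10,12-pentaene-4,14-diynoate F5. LiOH (THF–H2O, 0 °C) would give acid 35, this time isolated, and AgNO3 (10 mol %, acetone, rt, dark) would close it 5-exo-dig to 36.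

3. Step 23 (final Stille coupling). Transmetalation may be slow next to the crowded carbinol, the stannane may be lost by protodestannylation, and long contact with palladium may isomerise the polyene. The fallback changes the ring B partner from tin to boron; it sets out from 15 and comes back at 37. Copper-catalysed formal hydroboration of 15 (CuCl, PPh3, NaOt-Bu, B2pin2, MeOH, THF, rt) would give (1R,2R,4S)-2,6,6-trimethyl-1-[(E)-2-(4,4,5,5-tetramethyl-1,3,2-dioxaborolan-2-yl)ethenyl]cyclohexane-1,2,4-triol F6. Suzuki–Miyaura coupling of F6 with 36 (Pd(PPh3)4, K3PO4, THF–H2O, rt, dark) would give 37.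

Further compounds
F1 | step 8 | tert-butyldimethyl({(1R)-3,5,5-trimethyl-4-[(triisopropylsilyl)ethynyl]cyclohex-3-en-1-yl}oxy)silane | CC1=C(C#C[Si](C(C)C)(C(C)C)C(C)C)C(C)(C)C[C@H](O[Si](C)(C)C(C)(C)C)C1
F2 | step 8 | (1R)-4-ethynyl-3,5,5-trimethylcyclohex-3-en-1-ol | CC1=C(C#C)C(C)(C)C[C@H](O)C1
F3 | step 8 | (1S,3S,6S)-6-ethynyl-1,5,5-trimethyl-7-oxabicyclo[4.1.0]heptan-3-ol (oxirane cis to the hydroxyl) | C#C[C@@]12C(C)(C)C[C@H](O)C[C@]1(C)O2
F4 | step 22 | ethyl (2E)-2,3-dibromoprop-2-enoate | CCOC(=O)/C(Br)=C\Br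
F5 | step 22 | ethyl (2E,6E,8E,10E,12E)-2-bromo-15-[(4R)-4-hydroxy-2,6,6-trimethylcyclohex-1-en-1-yl]-6,13-dimethylpentadeca-2,6,8,10,12-pentaene-4,14-diynoate | CC1=C(C#C/C(C)=C/C=C/C=C/C=C(C)/C#C/C=C(Br)\C(=O)OCC)C(C)(C)C[C@H](O)C1
F6 | step 23 | (1R,2R,4S)-2,6,6-trimethyl-1-[(E)-2-(4,4,5,5-tetramethyl-1,3,2-dioxaborolan-2-yl)ethenyl]cyclohexane-1,2,4-triol | CC1(C)OB(/C=C/[C@@]2(O)C(C)(C)C[C@H](O)C[C@@]2(C)O)OC1(C)C
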